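The ring is numbered C1 (carbinol carbon bearing C7H2OBz), C2 (ketone), C3=C4, C5 (CHOBz), C6 (CHOH).
Cuts: the two benzoate C–O bonds (O5, O7) go first. The 4-hydroxy-enone is then folded back into a 1-methoxy-7-oxanorbornene ketal (bridge C5–O–C2) and C7 is raised to the acid level. Last, ring bonds C1–C2 and C5–C6 are cut together (retro-Diels–Alder) to give 2-methoxyfuran and a chiral (Z)-2,3-dioxygenated acrylate.
Enabling feature: the only ring alkene, C3=C4, sits between two oxygen-bearing carbons, C2 at the ketone level and C5 at the alcohol level. C2–C3=C4–C5 with these oxygens is therefore a 2-alkoxyfuran in disguise, and the C1/C6 cis-diol with C7 on C1 is the matching dienophile.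
Forward: the dienophile takes three steps and one [4+2] step builds the whole carbocycle. LiAlH4 strips the helpers (tert-butyl acetal, acetate) and sets C7, O7 is benzoylated, ketal hydrolysis unveils the enone and O5–H, and O5 is benzoylated.
Stereochemistry: the (R) centre of a D-serine-derived hydroxy acid is parked on a tert-butyl acetal carbon, erased, and regenerated at C1 by addition anti to tert-butyl. The Z alkene gives the C1/C6 cis-diol, and the exo mode puts O5 trans to O6.

Key step: step 4

Assumption: acid 1 is taken as a catalogue compound; otherwise it is one step from O-benzyl-D-serine by nitrous acid deamination, which proceeds with retention.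

Step 1
Reactants: 1 (R)-3-(benzyloxy)-2-hydroxypropanoic acid; 2 pivalaldehyde
Product: 3 (2R,5R)-5-(benzyloxymethyl)-2-tert-butyl-1,3-dioxolan-4-one
Conditions: 2 (1.5 equiv), TsOH·H2O (cat.), H2SO4 (cat.), pentane, reflux, Dean–Stark trap; crystallisation or chromatography
Reagents that add atoms: none
Why: Acid-catalysed acetalisation of an α-hydroxy acid with water removal (first half of a self-regeneration-of-stereocentres sequence): under equilibrating conditions the tert-butyl group settles cis to the C5 side chain, so the (R) centre of 1 is copied onto the acetal carbon as (2R), and the minor trans isomer, which would lead to the wrong enantiomer, is removed by purification.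

Step 2
Reactants: 3 (2R,5R)-5-(benzyloxymethyl)-2-tert-butyl-1,3-dioxolan-4-one
Product: 4 (2R,5R)-2-tert-butyl-5-(hydroxymethyl)-1,3-dioxolan-4-one
Conditions: H2 (1 atm), 10% Pd/C, EtOAc, rt
Reagents that add atoms: none
Why: Catalytic hydrogenolysis of a benzyl ether under neutral conditions leaves the acylal ring and both stereocentres untouched.

Step 3
Reactants: 4 (2R,5R)-2-tert-butyl-5-(hydroxymethyl)-1,3-dioxolan-4-one
Product: 6 (Z)-[(2R)-2-tert-butyl-5-oxo-1,3-dioxolan-4-ylidene]methyl acetate, via formyl lactone 5 (not isolated)
Conditions: Dess–Martin periodinane, CH2Cl2, 0 °C to rt, filtration through Celite; then Ac2O, Et3N, DMAP (cat.), CH2Cl2, 0 °C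
Reagents that add atoms: acetic anhydride CC(=O)OC(C)=O
Why: Dess–Martin oxidation gives the strongly enolised α-formyl lactone and O-acylation traps the enol: the ring stereocentre next to the carbonyl is erased on purpose while the acetal carbon keeps the chirality, and the acetoxy group should end anti to the lactone carbonyl and syn to the ring oxygen (Z), as is usual for O-functionalised hydroxymethylene lactones, because this geometry avoids the carbonyl–oxygen dipole clash and can be reached by DMAP-mediated equilibration.

Step 4
Reactants: 6 (Z)-[(2R)-2-tert-butyl-5-oxo-1,3-dioxolan-4-ylidene]methyl acetate; 7 2-methoxyfuran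
Product: 8 (1S,2S,2'R,3S,4R)-2'-tert-butyl-1-methoxy-5'-oxospiro[7-oxabicyclo[2.2.1]hept-5-ene-2,4'-[1,3]dioxolan]-3-yl acetate (lactone C=O exo; dioxolanone ring oxygen endo; acetate endo)
Conditions: 7 (4 equiv), BHT (cat.), solid K2CO3 (trace, acid scavenger), PhMe, 55 °C, sealed tube, dark; crude product taken on without heating
Reagents that add atoms: none
Why: Thermal normal-electron-demand Diels–Alder reaction: the HOMO of the donor-substituted furan 7 (largest coefficient at the unsubstituted C5) meets the LUMO of the lactone-conjugated alkene of 6 (largest coefficient at the CH(OAc) carbon) in a concerted but asynchronous suprafacial [4+2] transition state, so that furan C5 bonds to the acetoxy-bearing carbon (zeylenone C5–C6) and the methoxy-bearing furan C2 bonds to the lactone α-carbon (zeylenone C2–C1), the "ortho" orientation. The closest known reaction types are the cycloadditions of 2-alkoxy- and 2-silyloxyfurans with acrylate-type dienophiles and the exo- and face-selective cycloadditions of 2-tert-butyl-5-methylene-1,3-dioxolan-4-one with cyclic dienes. The one ring closed is the six-membered carbocycle C1–C6, formed intermolecularly in a boat-shaped [4πs+2πs] closure with the furan oxygen left as a bridge from C2 to C5 (7-oxanorbornene). C1 is set by the acetal carbon, whose tert-butyl group blocks one face of the flat dioxolanone so that 7 adds anti to it; C6 follows from C1 because addition is suprafacial on the Z alkene (both oxygens stay cis); C5 and the temporary ketal centre C2 follow from the exo mode (lactone C=O exo, ring oxygen and acetate endo) that s-cis-locked exocyclic α-oxyacrylates prefer on dipole and steric grounds, which places the bridge oxygen on C5 trans to the oxygen on C6. The step needs regio-, exo- and facial selectivity and must stay concerted enough that the enolate-like terminus does not expel acetate; the methoxy donor, the locked s-cis lactone, the tert-butyl acetal and acid-free conditions at moderate temperature are there to secure this. The bridgehead methoxy ketal stores C2 at the ketone level and O5 at the alcohol level, so no later oxidation is needed.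

Step 5
Reactants: 8 spiro Diels–Alder adduct
Product: 9 (1S,2S,3S,4R)-2-(hydroxymethyl)-1-methoxy-7-oxabicyclo[2.2.1]hept-5-ene-2,3-diol
Conditions: LiAlH4 (3 equiv), THF, −20 to 0 °C; H2O, 15% aq. NaOH, H2O
Reagents that add atoms: none
Why: Exhaustive LiAlH4 reduction of esters: hydride opens the dioxolanone at its acyl carbon, the released hemiacetal alkoxide sheds pivalaldehyde (reduced further), C7 reaches the CH2OH level and the acetate is cleaved, whereas the bridgehead ketal, the ring alkene and the four ring stereocentres are inert to basic hydride conditions.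

Step 6
Reactants: 9 (1S,2S,3S,4R)-2-(hydroxymethyl)-1-methoxy-7-oxabicyclo[2.2.1]hept-5-ene-2,3-diol
Product: 10 [(1S,2S,3S,4R)-2,3-dihydroxy-1-methoxy-7-oxabicyclo[2.2.1]hept-5-en-2-yl]methyl benzoate
Conditions: BzCl (1.05 equiv), pyridine, CH2Cl2, −20 °C
Reagents that add atoms: benzoyl chloride O=C(Cl)c1ccccc1
Why: Rate-controlled pyridine-mediated esterification: the primary C7 hydroxyl should react far faster than the endo secondary and the tertiary hydroxyl, and the basic medium keeps the acid-labile ketal closed.

Step 7
Reactants: 10 [(1S,2S,3S,4R)-2,3-dihydroxy-1-methoxy-7-oxabicyclo[2.2.1]hept-5-en-2-yl]methyl benzoate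
Product: 11 [(1S,5R,6S)-1,5,6-trihydroxy-2-oxocyclohex-3-en-1-yl]methyl benzoate
Conditions: 0.5 M aq. HCl, THF, 0 °C to rt
Reagents that add atoms: water O
Why: Acid-catalysed ketal hydrolysis driven by release of oxanorbornene strain: protonation of the bridge oxygen and push from the methoxy group break C2–O (never C5–O, so C5 keeps its configuration), water and loss of methanol give the C2 ketone conjugated with C3=C4, and the earlier benzoylation of O7 prevents capture of the oxocarbenium ion by a primary hydroxyl.

Step 8
Reactants: 11 [(1S,5R,6S)-1,5,6-trihydroxy-2-oxocyclohex-3-en-1-yl]methyl benzoate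
Product: 14 zeylenone, via diol boronate 12 (not isolated), via benzoylated boronate 13 (not isolated)
Conditions: PhB(OH)2 (1.05 equiv), 4 Å MS, CH2Cl2, rt; then BzCl (1.2 equiv), pyridine, DMAP (cat.), 0 °C; then pinacol, rt
Reagents that add atoms: benzoyl chloride O=C(Cl)c1ccccc1; phenylboronic acid OB(O)c1ccccc1 (its atoms are held only in 12 and 13)
Why: Transient cyclic boronate protection of a cis-1,2-diol followed by pyridine/DMAP acylation: only the cis C1/C6 pair can span a five-membered dioxaborolane, so the allylic C5 hydroxyl is the only free one when benzoyl chloride arrives, and transesterification with pinacol then frees the diol without base, touching no stereocentre.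

Compound list
1 | (R)-3-(benzyloxy)-2-hydroxypropanoic acid | OC(=O)[C@H](O)COCc1ccccc1 | starting material
2 | pivalaldehyde (2,2-dimethylpropanal) | CC(C)(C)C=O | starting material
3 | (2R,5R)-5-(benzyloxymethyl)-2-tert-butyl-1,3-dioxolan-4-one (cis) | CC(C)(C)[C@H]1OC(=O)[C@@H](COCc2ccccc2)O1 | intermediate
4 | (2R,5R)-2-tert-butyl-5-(hydroxymethyl)-1,3-dioxolan-4-one | CC(C)(C)[C@H]1OC(=O)[C@@H](CO)O1 | intermediate
5 | (2R)-2-tert-butyl-5-oxo-1,3-dioxolane-4-carbaldehyde (C4 labile, largely enolised) | CC(C)(C)[C@H]1OC(=O)C(C=O)O1 | intermediate
6 | (Z)-[(2R)-2-tert-butyl-5-oxo-1,3-dioxolan-4-ylidene]methyl acetate (OAc syn to ring O, anti to C=O) | CC(C)(C)[C@H]1OC(=O)/C(=C/OC(C)=O)O1 | intermediate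
7 | 2-methoxyfuran | COc1ccco1 | starting material
8 | (1S,2S,2'R,3S,4R)-2'-tert-butyl-1-methoxy-5'-oxospiro[7-oxabicyclo[2.2.1]hept-5-ene-2,4'-[1,3]dioxolan]-3-yl acetate | CO[C@@]12C=C[C@@H](O1)[C@H](OC(C)=O)[C@]23O[C@@H](C(C)(C)C)OC3=O | intermediate
9 | (1S,2S,3S,4R)-2-(hydroxymethyl)-1-methoxy-7-oxabicyclo[2.2.1]hept-5-ene-2,3-diol (both ring hydroxyls endo) | CO[C@@]12C=C[C@@H](O1)[C@H](O)[C@@]2(O)CO | intermediate
10 | [(1S,2S,3S,4R)-2,3-dihydroxy-1-methoxy-7-oxabicyclo[2.2.1]hept-5-en-2-yl]methyl benzoate | CO[C@@]12C=C[C@@H](O1)[C@H](O)[C@@]2(O)COC(=O)c3ccccc3 | intermediate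
11 | [(1S,5R,6S)-1,5,6-trihydroxy-2-oxocyclohex-3-en-1-yl]methyl benzoate | O=C(OC[C@@]1(O)C(=O)C=C[C@@H](O)[C@@H]1O)c1ccccc1 | intermediate
12 | cyclic phenylboronate of the C1/C6 cis-diol of 11 (C5–OH free) | O=C(OC[C@]12OB(c3ccccc3)O[C@H]1[C@H](O)C=CC2=O)c4ccccc4 | intermediate
13 | cyclic phenylboronate of the C1/C6 cis-diol of zeylenone | O=C(OC[C@]12OB(c3ccccc3)O[C@H]1[C@H](OC(=O)c4ccccc4)C=CC2=O)c5ccccc5 | intermediate
14 | zeylenone, [(1S,5R,6S)-5-(benzoyloxy)-1,6-dihydroxy-2-oxocyclohex-3-en-1-yl]methyl benzoate | O=C(OC[C@@]1(O)C(=O)C=C[C@@H](OC(=O)c2ccccc2)[C@@H]1O)c1ccccc1 | target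

Total steps: 8. Longest linear sequence: 8 (1 to 14; 2 and 7 are bought).

Steps most likely to fail

Step 4. The cycloaddition of a trisubstituted alkene flanked by two oxygen donors may be slow or reversible. It may also drift into a stepwise path in which the zwitterion expels acetate (net vinylic substitution) or the furan rearomatises, and exo or facial selectivity may erode.
- Fallback (sets out from 7, returns at 9): the two oxygens are tied back in a cyclic carbonate, which cannot depart and lowers the LUMO. The absolute configuration is then settled afterwards by resolution instead of by an auxiliary.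
- Bought methyl 2-oxo-1,3-dioxolane-4-carboxylate is brominated at the captodative ring carbon (NBS, AIBN, PhCF3, reflux) to methyl 4-bromo-2-oxo-1,3-dioxolane-4-carboxylate F1.
- Et3N removes HBr to give methyl 2-oxo-1,3-dioxole-4-carboxylate F2.
- Cycloaddition with 7, in which the innate endo preference of the carbonate and the exo preference of the α-substituted ester reinforce each other, should give the racemic carbonate adduct F3.
- LiAlH4 takes ester and carbonate down to the racemic triol F4, and preparative chromatography on a chiral stationary phase delivers 9.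

Step 3. The formyl lactone may hydrate or decompose before it is trapped, and the enol acylation may give the wrong alkene geometry or a mixture that does not equilibrate.
- Fallback (sets out from 4, returns at 6): the alkene is made by bromination–dehydrobromination, the standard way to 5-alkylidene derivatives of such acetals, instead of by oxidation.
- 4 is acetylated (Ac2O, pyridine) to [(2R,4R)-2-tert-butyl-5-oxo-1,3-dioxolan-4-yl]methyl acetate F5.
- Radical bromination (NBS, AIBN, PhCF3, reflux) at the captodative ring carbon, anti to tert-butyl, gives the tertiary ring bromide F6.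
- Et3N removes HBr towards the side chain to give 6.

Step 8. Boronate formation may be incomplete or the boronate may exchange during acylation, so that O6 is benzoylated or the benzoate migrates. Base-induced loss of the γ-benzoate from the enone is a further risk.
- Fallback (sets out from 11, returns at 14): a robust, isolated acetal replaces the transient boronate.
- 11 with 2,2-dimethoxypropane and PPTS gives the C1/C6 acetonide F7. The trans C5/C6 pair cannot compete and O7 is already acylated.
- BzCl, pyridine and DMAP give zeylenone acetonide F8, and aqueous trifluoroacetic acid in CH2Cl2 at 0 °C releases 14.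

Further compounds
F1 | step 4 | methyl 4-bromo-2-oxo-1,3-dioxolane-4-carboxylate (racemic) | COC(=O)C1(Br)COC(=O)O1
F2 | step 4 | methyl 2-oxo-1,3-dioxole-4-carboxylate | COC(=O)C1=COC(=O)O1
F3 | step 4 | racemic carbonate adduct: methyl 1-methoxy-7-oxabicyclo[2.2.1]hept-5-ene-2-exo-carboxylate 2,3-endo-cyclic carbonate (drawn as the enantiomer that leads to 9) | CO[C@@]12C=C[C@@H](O1)[C@@H]3OC(=O)O[C@]23C(=O)OC
F4 | step 4 | racemic triol, rac-9 (drawn as the enantiomer that is kept) | CO[C@@]12C=C[C@@H](O1)[C@H](O)[C@@]2(O)CO
F5 | step 3 | [(2R,4R)-2-tert-butyl-5-oxo-1,3-dioxolan-4-yl]methyl acetate | CC(C)(C)[C@H]1OC(=O)[C@@H](COC(C)=O)O1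
F6 | step 3 | tertiary ring bromide: [(2S)-4-bromo-2-tert-butyl-5-oxo-1,3-dioxolan-4-yl]methyl acetate, Br trans to tert-butyl | CC(C)(C)[C@H]1OC(=O)[C@@](Br)(COC(C)=O)O1
F7 | step 8 | C1/C6 acetonide of 11 | O=C(OC[C@]12OC(C)(C)O[C@H]1[C@H](O)C=CC2=O)c3ccccc3
F8 | step 8 | zeylenone acetonide (C1/C6) | O=C(OC[C@]12OC(C)(C)O[C@H]1[C@H](OC(=O)c3ccccc3)C=CC2=O)c4ccccc4
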